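**Reading of the target (one line):** the SMILES is read as 6α-angeloyloxysclareol, i.e. the natural (13R)-labd-14-ene-8α,13-diol skeleton (5α-H, 9α-H, 10β-CH3, 8α-OH) with an equatorial 6α (6S) ester of (Z)-2-methylbut-2-enoic acid; compounds 1, 3 and 4 are taken as commercial.

## Retrosynthetic overview

1. No ring is built: rings A and B (trans-decalin), the side chain and the C5, C8, C9, C10 and C13 stereocentres are bought intact in (−)-sclareol (1).
2. Key disconnection C6–O: an enzyme-controlled C6α–H hydroxylation of 1 gives triol 2 and sets the only new stereocentre (6S).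
3. Ester O–C(=O) disconnection: angelic acid (3) is activated with 2,4,6-trichlorobenzoyl chloride (4) as mixed anhydride 5; the Z geometry is bought in 3.
4. 2 + 5 give target 6 by DMAP-free acylation of the only secondary hydroxyl.

## Route

Step 1
Reactants: 1 (−)-sclareol, (13R)-labd-14-ene-8α,13-diol
Product: 2 6α-hydroxysclareol, (13R)-labd-14-ene-6α,8α,13-triol
Conditions: engineered cytochrome P450 BM3 (CYP102A1) variant, a heme-iron enzyme (0.2 mol%), NADP+ (2 mol%), D-glucose (1.5 equiv), glucose dehydrogenase, catalase, air, K2HPO4/KH2PO4 buffer pH 8.0, 2% hydroxypropyl-β-cyclodextrin, 25 °C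
Reagents that add atoms: dioxygen, O=O
Why: Proposed new method: a laboratory-evolved self-sufficient P450 BM3 variant (new catalyst; focused library at active-site positions 75, 78, 82, 87, 263, 328 and 437 on an F87A terpenoid-accepting parent, with polar residues introduced to hydrogen-bond the 8α- and 13-hydroxyls) is designed to hold the α face of ring B over the heme, so that the oxoiron (tetravalent iron) porphyrin radical cation abstracts the exposed equatorial 6α-H and rebounds OH on the same face with retention, giving 6α-OH (6S), while the 6β face is blocked by the axial methyls on C4 and C10 (which also slows over-oxidation to the ketone, since the remaining 6β-H is buried) and the vinyl group is kept in the access channel away from iron; the closest known reaction type is P450 BM3-variant and fungal whole-cell hydroxylation of labdane and drimane terpenoids at ring methylenes (e.g. sclareolide at C3), for which no C6α-selective catalyst on sclareol exists.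

Step 2
Reactants: 3 angelic acid, (Z)-2-methylbut-2-enoic acid; 4 2,4,6-trichlorobenzoyl chloride
Product: 5 angelic 2,4,6-trichlorobenzoic anhydride
Conditions: Et3N (1.05 equiv), toluene, 0 °C to rt, 2 h; filter off Et3N·HCl, concentrate, use at once
Reagents that add atoms: none
Why: Mixed-anhydride formation (Yamaguchi activation): triethylammonium angelate attacks the acid chloride, and with no nucleophilic catalyst present the Z alkene is not isomerised; no stereocentre is formed.

Step 3
Reactants: 2 6α-hydroxysclareol; 5 angelic 2,4,6-trichlorobenzoic anhydride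
Product: 6 (13R)-6α-[(Z)-2-methylbut-2-enoyloxy]labd-14-ene-8α,13-diol (target)
Conditions: 5 (3 equiv), Et3N (4 equiv), toluene, 80 °C, 36 h, no DMAP
Reagents that add atoms: none
Why: Yamaguchi-type thermal esterification without DMAP: the secondary equatorial 6α-OH attacks the angeloyl carbonyl (the aroyl carbonyl is shielded by two ortho chlorines), the tertiary 8α- and 13-hydroxyls do not react, Et3N buffers the acid so the tertiary allylic alcohol does not ionise, the absence of a nucleophilic catalyst suppresses Z-to-E isomerisation, and C6 keeps its configuration because the C6–O bond is not broken.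

## Compound list

1 | (−)-sclareol, (13R)-labd-14-ene-8α,13-diol (5α-H, 9α-H, 10β-CH3, 8α-OH, 8β-CH3) | C=C[C@](C)(O)CC[C@@H]1[C@@]2(C)CCCC(C)(C)[C@@H]2CC[C@@]1(C)O | starting material
2 | 6α-hydroxysclareol, (13R)-labd-14-ene-6α,8α,13-triol (6S, equatorial OH) | C=C[C@](C)(O)CC[C@@H]1[C@@]2(C)CCCC(C)(C)[C@@H]2[C@@H](O)C[C@@]1(C)O | intermediate
3 | angelic acid, (Z)-2-methylbut-2-enoic acid | C/C=C(/C)C(=O)O | starting material
4 | 2,4,6-trichlorobenzoyl chloride | O=C(Cl)c1c(Cl)cc(Cl)cc1Cl | starting material
5 | angelic 2,4,6-trichlorobenzoic anhydride, (Z)-2-methylbut-2-enoyl 2,4,6-trichlorobenzoate | C/C=C(/C)C(=O)OC(=O)c1c(Cl)cc(Cl)cc1Cl | intermediate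
6 | (13R)-6α-[(Z)-2-methylbut-2-enoyloxy]labd-14-ene-8α,13-diol, 6α-angeloyloxysclareol | C=C[C@](C)(O)CC[C@@H]1[C@@]2(C)CCCC(C)(C)[C@@H]2[C@@H](OC(=O)/C(C)=C\C)C[C@@]1(C)O | target

## Summary

Total step count: 3. Longest linear sequence: 2 steps (1 → 2 → 6).

Steps most likely to fail, in order of risk:

**Step 1 (the new enzymatic hydroxylation).** Risk: no variant reaches useful C6α selectivity or activity (competing C3, C18 or C11 hydroxylation, or vinyl epoxidation). The fallback uses known reactions, sets out from 1 and returns at 2: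
- Acetylate both tertiary hydroxyls (AcCl, PhNMe2, CH2Cl2) to sclareol 8,13-di-O-acetate F1.
- Eliminate the ring acetate thermally (NaHCO3, DMSO, 140 °C; the exocyclic alkene is the main isomer) to (13R)-manool acetate F2.
- Saponify (KOH, MeOH/H2O, 60 °C) to (13R)-manool F3.
- Move the exocyclic alkene into the ring through the allyl anion (KOtBu, DMSO, 60 °C) to (13R)-labda-7,14-dien-13-ol F4, purified on AgNO3–silica. C7–H is removed faster than the hindered C9–H, and the vinyl group has no allylic hydrogen.
- Oxidise the allylic C6 position (Rh2(cap)4, dirhodium tetrakis(caprolactamate), tBuOOH, K2CO3, CH2Cl2) to (13R)-13-hydroxylabda-7,14-dien-6-one F5.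
- Epoxidise nucleophilically from the α face, anti to the C10 methyl (H2O2, NaOH, MeOH, 0 °C), to (13R)-7α,8α-epoxy-13-hydroxylabd-14-en-6-one F6.
- Open the Cα–O bond reductively (SmI2, THF/MeOH, −78 °C) to (13R)-8α,13-dihydroxylabd-14-en-6-one F7, which already has the sclareol C8 centre.
- Reduce the ketone with dissolving metal (Li, NH3/THF, tBuOH, −78 °C). This gives the thermodynamically preferred equatorial alcohol (the 6β epimer would be 1,3-diaxial to two methyls) and so arrives at 2.

**Step 3 (angeloylation).** Risk: slow acylation of the hindered 6α-OH and partial Z-to-E isomerisation to the tiglate at 80 °C. The fallback sets out from 2 and returns at 6, building the Z alkene after the ester is in place. Esterify with 2-[bis(2,2,2-trifluoroethoxy)phosphoryl]propanoic acid (EDC·HCl, DMAP, CH2Cl2; nothing to isomerise) to the 6α-O-[2-(bis(2,2,2-trifluoroethoxy)phosphoryl)propanoyl] derivative of 2 F8. Then a Still–Gennari olefination with acetaldehyde (KN(SiMe3)2 3.2 equiv to cover the two tertiary hydroxyls, 18-crown-6, THF, −78 °C) gives the (Z)-2-methylbut-2-enoate 6.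

**Step 2 (mixed anhydride).** Risk: the mixed anhydride disproportionates on concentration or is later attacked at the aroyl carbonyl. The fallback sets out from 3 and returns at 6. Dehydrate 3 (2 equiv) with dicyclohexylcarbodiimide (CH2Cl2, 0 °C, filter the urea) to the symmetrical angelic anhydride F9. Then acylate the lithium alkoxide of 2 (LiN(SiMe3)2 1.05 equiv, THF, −20 to 0 °C, then the anhydride); this is a base-mediated, nucleophile-free acylation at low temperature that reaches 6 directly.

## Further compounds

F1 | step 1 | sclareol 8,13-di-O-acetate | C=C[C@](C)(OC(C)=O)CC[C@@H]1[C@@]2(C)CCCC(C)(C)[C@@H]2CC[C@@]1(C)OC(C)=O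
F2 | step 1 | (13R)-labda-8(17),14-dien-13-yl acetate (manool acetate) | C=C[C@](C)(OC(C)=O)CC[C@@H]1[C@@]2(C)CCCC(C)(C)[C@@H]2CCC1=C
F3 | step 1 | (13R)-labda-8(17),14-dien-13-ol (manool) | C=C[C@](C)(O)CC[C@@H]1[C@@]2(C)CCCC(C)(C)[C@@H]2CCC1=C
F4 | step 1 | (13R)-labda-7,14-dien-13-ol | C=C[C@](C)(O)CC[C@@H]1[C@@]2(C)CCCC(C)(C)[C@@H]2CC=C1C
F5 | step 1 | (13R)-13-hydroxylabda-7,14-dien-6-one | C=C[C@](C)(O)CC[C@@H]1[C@@]2(C)CCCC(C)(C)[C@@H]2C(=O)C=C1C
F6 | step 1 | (13R)-7α,8α-epoxy-13-hydroxylabd-14-en-6-one | C=C[C@](C)(O)CC[C@@H]1[C@@]2(C)CCCC(C)(C)[C@@H]2C(=O)[C@H]3O[C@@]13C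
F7 | step 1 | (13R)-8α,13-dihydroxylabd-14-en-6-one | C=C[C@](C)(O)CC[C@@H]1[C@@]2(C)CCCC(C)(C)[C@@H]2C(=O)C[C@@]1(C)O
F8 | step 3 | 6α-O-[2-(bis(2,2,2-trifluoroethoxy)phosphoryl)propanoyl] derivative of 2 (epimers at the phosphonate α-carbon) | C=C[C@](C)(O)CC[C@@H]1[C@@]2(C)CCCC(C)(C)[C@@H]2[C@@H](OC(=O)C(C)P(=O)(OCC(F)(F)F)OCC(F)(F)F)C[C@@]1(C)O
F9 | step 2 | angelic anhydride, (Z)-2-methylbut-2-enoic anhydride | C/C=C(/C)C(=O)OC(=O)/C(C)=C\C
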